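I cannot reach the end of these flasks with a clock: neither run shows substrate or partner. A ratio of rates may do what a clock can't.

| flask | substrate | partner | remark | time |
|---|---|---|---|---|
| east | 10 mM | 7.3 mM | run made earlier |  |
| west | 10 mM | 23 mM | run made earlier |  |
| Thursday's | 10 mM | 5.00 mM |  | 2.5 min |
| Wednesday's | 10 mM | 12.0 mM |  | 2.5 min |
| Saturday's | 10 mM | 20.0 mM |  | 2.5 min |

| run | time / s | single product / % | tris adduct / % |
|---|---|---|---|
| east | 15.0 | 9 | 0 |
| east | 30.0 | 19 | 3 |
| east | 50.0 | 15 | 4 |
| east | 60.0 | 18 | 2 |
| east | 80.0 | 16 | 7 |
| west | 10.0 | 18 | 3 |
| west | 20.0 | 19 | 6 |
| west | 40.0 | 17 | 17 |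
| west | 50.0 | 14 | 19 |
| west | 80.0 | 6 | 31 |

(readings scatter by 2 percentage points)

- a reading or a percentage of tris adduct counts all its forms, free or not

- single product at the end, in percent of the substrate charged, for each flask in turn (Thursday's, Wednesday's, Saturday's)

First I compare the early making of single product. West reaches 18% in 10.0 s and east 9% in 15.0 s, so:

west's rate / east's rate = 3.00, against a partner ratio of 3.15

Making therefore goes with partner, and I take it that using single product does too. With s and m as the fractions of the charge left as substrate and standing as single product, and p as partner:

making / using = (k_make · s · p) / (k_use · m · p) = (k_make · s) / (k_use · m)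

Partner and time have dropped out. Single product stands at its top where this ratio is one, at m = s · k_make / k_use, and k_make / k_use is a selectivity factor. At equal s, then, the top doesn't move with partner.

The runs cannot test that, as neither shows s, and a single reading scatters by 2 percentage points. So I take a level rather than one high point: west's readings from 10.0 s to 40.0 s average 18.0%, which I carry as the top of single product, a reading of west and no constant, and east's top may stand elsewhere.

The asked 2.5 min is later than the last reading of either run, so I expect all three flasks past the point where the ratio is one, and below the top. At 80.0 s east still reads 16% but west has fallen to 6%, so I place the ends in falling order as partner rises. I commit to that order and bound, without numbers of my own.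

The forecast gives 16%, 12% and 7.5%, which fit that order, and says single product “settles where the feed balances loss”.

The flasks end at 12.4% for Thursday's, 10.7% for Wednesday's and 5.83% for Saturday's.

    substrate + partner → single product + by-product (k = 1.70 /M/s)
    partner + single product → bis adduct + by-product (k = 3.60 /M/s)
    partner + bis adduct → tris adduct + by-product (k = 2.20 /M/s)
    tris adduct → over-reaction product (k = 0.00190 /s)
    crystals ⇌ tris adduct, rate k5*(cs5 - [tris adduct]) while solid is left; crystals form when [tris adduct] > cs5 (solubility = 4.80 mM, k = 1.10 /s)
    2 substrate → homo dimer (k = 1.20 /M/s)

In Thursday's flask, single product is made 2.86 times as fast as it is used up at 0.344 min. At 2.50 min that ratio is 0.613, so the flask has crossed one. Against the top of 18.0%, Thursday's end stands at 0.689, Wednesday's at 0.594 and Saturday's at 0.324.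

The data come from a simulation on assumed constants, and the scatter is random.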